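**Retrosynthetic overview**

1. Target 31 comes from Yamaguchi acylation of the 8β-hydroxyl of epoxy lactone 26 with the preformed (2R,3S)-epoxy acid 29 (Sharpless epoxidation of tiglyl alcohol); 26 comes from peripheral epoxidation of the 1(10)E alkene of macrolactone 24.
2. 24 comes from bromo enal 22 by forming C6–C7: a chromium-catalysed, ligand-controlled macrocyclising 2-(methoxycarbonyl)allylation closes the ten-membered carbocycle and, after lactonisation, the α-methylene-γ-lactone (proposed new step).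
3. 22 comes from a linear C12 chain: Morita–Baylis–Hillman reaction and SN2' bromination at the C7 aldehyde; the 4Z alkene comes from a temporary butenolide (Bestmann ylide on an α-hydroxy ketone) that is opened by reduction.
4. The chain comes from E-alkenyl iodide 5 (Negishi carboalumination of a glycidol-derived alkyne; C8 stereocentre and 1(10)E alkene) and methyl (S)-glycidate 6 (C3 stereocentre).
5. Ring order: temporary butenolide (steps 7–8, opened again), then carbocycle and γ-lactone together (step 17), then the 1,10-epoxide (step 18); the side-chain oxirane arrives preformed (step 22).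

Assumption: the database structure is taken literally ((R)-2-methylbutanoate at C3; (2R,3S)-2,3-dimethyloxirane-2-carboxylate with cis methyls at C8); 1, 6, 14, 18 and 27 are bought; TBS = tert-butyldimethylsilyl, PMB = 4-methoxybenzyl; germacrane numbering is used (C1–C10 ring, C11–C13 lactone, C14 on C10, C15 on C4).

**Route**

Step 1
Reactants: 1 (R)-2-{[(4-methoxybenzyl)oxy]methyl}oxirane
Product: 2 (R)-1-(PMBO)pent-4-yn-2-ol
Conditions: LiC≡CH·H2NCH2CH2NH2, DMSO, rt; then H2O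
Reagents that add atoms: lithium acetylide ethylenediamine complex, [Li+].[C-]#C.NCCN
Why: SN2 opening of the terminal epoxide at its CH2 carbon by the acetylide leaves the C–O bond of the stereocentre (future C8) untouched, so its configuration comes unchanged from 1.

Step 2
Reactants: 2 (R)-1-(PMBO)pent-4-yn-2-ol
Product: 3 (R)-tert-butyldimethyl{[1-(PMBO)pent-4-yn-2-yl]oxy}silane
Conditions: TBSCl, imidazole, DMF, rt
Reagents that add atoms: tert-butyldimethylsilyl chloride, CC(C)(C)[Si](C)(C)Cl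
Why: Standard silylation of a secondary alcohol, giving a group that survives organometallic, hydride and oxidative steps up to step 19.

Step 3
Reactants: 3 (R)-tert-butyldimethyl{[1-(PMBO)pent-4-yn-2-yl]oxy}silane
Product: 5 (R,E)-tert-butyl{[5-iodo-4-methyl-1-(PMBO)pent-4-en-2-yl]oxy}dimethylsilane, via alkenyldimethylalane 4 (not isolated)
Conditions: Me3Al, (C5H5)2ZrCl2 (20 mol %), CH2Cl2, 0 °C to rt; then I2, THF, −30 °C
Reagents that add atoms: trimethylaluminium, C[Al](C)C; iodine, [I][I]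
Why: Negishi zirconium-catalysed carboalumination adds methyl and aluminium syn across the alkyne with methyl on the internal carbon, and iodinolysis with retention gives only the E-iodide, which fixes the 1(10)E geometry.

Step 4
Reactants: 5 (R,E)-tert-butyl{[5-iodo-4-methyl-1-(PMBO)pent-4-en-2-yl]oxy}dimethylsilane; 6 methyl (S)-oxirane-2-carboxylate
Product: 8 methyl (2S,4E,7R)-2-hydroxy-5-methyl-8-(PMBO)-7-(TBSO)oct-4-enoate, via alkenylmagnesium chloride 7 (not isolated)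
Conditions: i-PrMgCl·LiCl, THF, 0 °C to rt; then 6, CuI (10 mol %), THF, −40 °C; then H2O
Reagents that add atoms: none
Why: Iodine–magnesium exchange keeps the alkene geometry and the copper-catalysed SN2 opening takes place at the CH2 of the glycidate, so C3 keeps the (S) configuration of 6 and the C1–C2 bond is formed.

Step 5
Reactants: 8 methyl (2S,4E,7R)-2-hydroxy-5-methyl-8-(PMBO)-7-(TBSO)oct-4-enoate
Product: 9 (2S,4E,7R)-2-hydroxy-N-methoxy-N,5-dimethyl-8-(PMBO)-7-(TBSO)oct-4-enamide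
Conditions: MeNH(OMe)·HCl, i-PrMgCl, THF, −20 °C
Reagents that add atoms: N,O-dimethylhydroxylamine hydrochloride, CNOC.Cl
Why: Aminolysis of the ester by the magnesium amide (Weinreb amide formation) does not touch the α-stereocentre.

Step 6
Reactants: 9 (2S,4E,7R)-2-hydroxy-N-methoxy-N,5-dimethyl-8-(PMBO)-7-(TBSO)oct-4-enamide
Product: 10 (3S,5E,8R)-3-hydroxy-6-methyl-9-(PMBO)-8-(TBSO)non-5-en-2-one
Conditions: MeMgBr (3 equiv), THF, 0 °C; then H2O
Reagents that add atoms: methylmagnesium bromide, C[Mg]Br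
Why: Weinreb ketone synthesis, in which the chelated tetrahedral adduct prevents over-addition and delivers the methyl ketone (C15 introduced) with C3 unchanged.

Step 7
Reactants: 10 (3S,5E,8R)-3-hydroxy-6-methyl-9-(PMBO)-8-(TBSO)non-5-en-2-one
Product: 11 (S)-4-methyl-5-[(2E,5R)-3-methyl-6-(PMBO)-5-(TBSO)hex-2-en-1-yl]furan-2(5H)-one
Conditions: Ph3P=C=C=O, toluene, 90 °C
Reagents that add atoms: (triphenylphosphoranylidene)ketene, O=C=C=P(c1ccccc1)(c1ccccc1)c1ccccc1
Why: The hydroxyl adds to the Bestmann ylide and the resulting ester ylide undergoes intramolecular Wittig olefination with the ketone, so the butenolide ring forces C3 and C6 cis on the new C4=C5 bond (the future 4Z alkene) under neutral conditions that do not epimerise C3.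

Step 8
Reactants: 11 (S)-4-methyl-5-[(2E,5R)-3-methyl-6-(PMBO)-5-(TBSO)hex-2-en-1-yl]furan-2(5H)-one
Product: 12 (2Z,4S,6E,9R)-3,7-dimethyl-10-(PMBO)-9-(TBSO)deca-2,6-diene-1,4-diol
Conditions: i-Bu2AlH (4 equiv), CH2Cl2, −78 to 0 °C; then aq KNaC4H4O6
Reagents that add atoms: none
Why: 1,2-Hydride reduction of the unsaturated lactone to the diol keeps the Z geometry that the ring had locked in.

Step 9
Reactants: 12 (2Z,4S,6E,9R)-3,7-dimethyl-10-(PMBO)-9-(TBSO)deca-2,6-diene-1,4-diol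
Product: 13 (2Z,4S,6E,9R)-3,7-dimethyl-10-(PMBO)-1,9-bis(TBSO)deca-2,6-dien-4-ol
Conditions: TBSCl (1.05 equiv), imidazole, CH2Cl2, −20 °C
Reagents that add atoms: tert-butyldimethylsilyl chloride, CC(C)(C)[Si](C)(C)Cl
Why: Silylation is selective for the primary allylic hydroxyl over the hindered secondary one.

Step 10
Reactants: 13 (2Z,4S,6E,9R)-3,7-dimethyl-10-(PMBO)-1,9-bis(TBSO)deca-2,6-dien-4-ol; 14 (R)-2-methylbutanoic acid
Product: 15 (2Z,4S,6E,9R)-3,7-dimethyl-10-(PMBO)-1,9-bis(TBSO)deca-2,6-dien-4-yl (R)-2-methylbutanoate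
Conditions: DCC, DMAP (cat.), CH2Cl2, 0 °C to rt
Reagents that add atoms: none
Why: Steglich esterification acylates O3 with retention at C3 and without a base strong enough to epimerise the α-stereocentre of the acid.

Step 11
Reactants: 15 (2Z,4S,6E,9R)-3,7-dimethyl-10-(PMBO)-1,9-bis(TBSO)deca-2,6-dien-4-yl (R)-2-methylbutanoate
Product: 16 (2Z,4S,6E,9R)-10-hydroxy-3,7-dimethyl-1,9-bis(TBSO)deca-2,6-dien-4-yl (R)-2-methylbutanoate
Conditions: DDQ, CH2Cl2/pH 7 buffer, 0 °C
Reagents that add atoms: none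
Why: Oxidative cleavage of the 4-methoxybenzyl ether through its benzylic oxocarbenium ion leaves silyl ethers, ester and alkenes intact.

Step 12
Reactants: 16 (2Z,4S,6E,9R)-10-hydroxy-3,7-dimethyl-1,9-bis(TBSO)deca-2,6-dien-4-yl (R)-2-methylbutanoate
Product: 17 (2Z,4S,6E,9R)-3,7-dimethyl-10-oxo-1,9-bis(TBSO)deca-2,6-dien-4-yl (R)-2-methylbutanoate
Conditions: Dess–Martin periodinane, CH2Cl2, 0 °C
Reagents that add atoms: none
Why: Dess–Martin oxidation gives the α-silyloxy aldehyde under non-basic conditions that do not epimerise C8.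

Step 13
Reactants: 17 (2Z,4S,6E,9R)-3,7-dimethyl-10-oxo-1,9-bis(TBSO)deca-2,6-dien-4-yl (R)-2-methylbutanoate; 18 methyl acrylate
Product: 19 methyl (4R,6E,9S,10Z)-3-hydroxy-6,10-dimethyl-9-{[(R)-2-methylbutanoyl]oxy}-2-methylidene-4,12-bis(TBSO)dodeca-6,10-dienoate (C3 epimers)
Conditions: 18 (excess), DABCO, MeOH (cat.), rt, 5 d
Reagents that add atoms: none
Why: Morita–Baylis–Hillman reaction forms the C7–C11 bond, and the new carbinol centre is left as a mixture because it becomes sp2 in step 14.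

Step 14
Reactants: 19 methyl (4R,6E,9S,10Z)-3-hydroxy-6,10-dimethyl-9-{[(R)-2-methylbutanoyl]oxy}-2-methylidene-4,12-bis(TBSO)dodeca-6,10-dienoate
Product: 20 methyl (2Z,4R,6E,9S,10Z)-2-(bromomethyl)-6,10-dimethyl-9-{[(R)-2-methylbutanoyl]oxy}-4,12-bis(TBSO)dodeca-2,6,10-trienoate
Conditions: NBS, Me2S, CH2Cl2, 0 °C
Reagents that add atoms: N-bromosuccinimide, O=C1CCC(=O)N1Br
Why: The alkoxysulfonium salt (Corey–Kim type activation) is displaced by bromide in SN2' fashion to give the conjugated Z-configured 2-(bromomethyl)enoate, with C8 not involved.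

Step 15
Reactants: 20 methyl (2Z,4R,6E,9S,10Z)-2-(bromomethyl)-6,10-dimethyl-9-{[(R)-2-methylbutanoyl]oxy}-4,12-bis(TBSO)dodeca-2,6,10-trienoate
Product: 21 methyl (2Z,4R,6E,9S,10Z)-2-(bromomethyl)-12-hydroxy-6,10-dimethyl-9-{[(R)-2-methylbutanoyl]oxy}-4-(TBSO)dodeca-2,6,10-trienoate
Conditions: HF·pyridine, pyridine, THF, 0 °C
Reagents that add atoms: none
Why: Fluoride-mediated desilylation is much faster for the primary allylic silyl ether than for the hindered secondary one at C8.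

Step 16
Reactants: 21 methyl (2Z,4R,6E,9S,10Z)-2-(bromomethyl)-12-hydroxy-6,10-dimethyl-9-{[(R)-2-methylbutanoyl]oxy}-4-(TBSO)dodeca-2,6,10-trienoate
Product: 22 methyl (2Z,4R,6E,9S,10Z)-2-(bromomethyl)-6,10-dimethyl-9-{[(R)-2-methylbutanoyl]oxy}-12-oxo-4-(TBSO)dodeca-2,6,10-trienoate
Conditions: Dess–Martin periodinane, CH2Cl2, 0 °C
Reagents that add atoms: none
Why: Dess–Martin oxidation of the allylic alcohol gives the Z-enal without acid or base that would isomerise it.

Step 17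
Reactants: 22 methyl (2Z,4R,6E,9S,10Z)-2-(bromomethyl)-6,10-dimethyl-9-{[(R)-2-methylbutanoyl]oxy}-12-oxo-4-(TBSO)dodeca-2,6,10-trienoate
Product: 24 (1(10)E,4Z)-3β-[(R)-2-methylbutanoyloxy]-8β-(TBSO)germacra-1(10),4,11(13)-trien-12,6α-olide (H-7α), via silylated seco ester 23 (not isolated)
Conditions: CrCl2 (20 mol %), L (24 mol %), Mn powder, Me3SiCl, i-Pr2NEt, THF, slow addition of 22 (final 2 mM), rt; then 1 M HCl, THF, 0 °C [L = 3,6-di-tert-butyl-1,8-bis((S)-4-isopropyl-4,5-dihydrooxazol-2-yl)-9H-carbazole]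
Reagents that add atoms: none
Why: Proposed new method: a catalytic, ligand-controlled macrocyclising 2-(methoxycarbonyl)allylation of Nozaki–Hiyama–Kishi (Barbier) type, in which divalent chromium bound to L inserts into the allylic C–Br bond (Mn regenerates it), the σ-allyl trivalent chromium species equilibrates by 1,3-metallotropy and adds through its γ-carbon C7 to the chromium-bound Z-enal in a chair transition state, the tridentate bis(oxazolinyl)carbazolide shields the Re face of C6 so that attack on the Si face sets C6 as R (6α-oxygen), the ten-membered tether holds C5 and C8 pseudo-equatorial so that H-6 and H-7 end up trans (C7 set), Me3SiCl silylates the chromium alkoxide to turn the metal over, and acid then cleaves the silyl ether of 23 and closes the γ-lactone; the closest known reaction types are the intermolecular chromium-catalysed enantioselective 2-(alkoxycarbonyl)allylation of aldehydes and the stoichiometric CrCl2 Barbier macrocyclisations used for ten-membered germacranolide rings.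

Step 18
Reactants: 24 (1(10)E,4Z)-3β-[(R)-2-methylbutanoyloxy]-8β-(TBSO)germacra-1(10),4,11(13)-trien-12,6α-olide
Product: 25 (4Z)-1β,10α-epoxy-3β-[(R)-2-methylbutanoyloxy]-8β-(TBSO)germacra-4,11(13)-dien-12,6α-olide
Conditions: mCPBA (1.05 equiv), NaHCO3, CH2Cl2, 0 °C
Reagents that add atoms: 3-chloroperbenzoic acid, OOC(=O)c1cccc(Cl)c1
Why: Prilezhaev epoxidation attacks only the electron-rich 1(10) alkene (C4=C5 is flanked by two acyloxy-bearing carbons and C11=C13 is conjugated), and in the expected ring conformation with C14 on the β-face the peracid can reach only the outer face, which gives the 1β,10α (1R,10R) epoxide.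

Step 19
Reactants: 25 (4Z)-1β,10α-epoxy-3β-[(R)-2-methylbutanoyloxy]-8β-(TBSO)germacra-4,11(13)-dien-12,6α-olide
Product: 26 (4Z)-1β,10α-epoxy-8β-hydroxy-3β-[(R)-2-methylbutanoyloxy]germacra-4,11(13)-dien-12,6α-olide
Conditions: HF·pyridine, pyridine, THF, 0 °C to rt
Reagents that add atoms: none
Why: Buffered fluoride cleavage of the silyl ether leaves the epoxide, the ester and the α-methylene lactone intact.

Step 20
Reactants: 27 (E)-2-methylbut-2-en-1-ol
Product: 28 [(2S,3S)-2,3-dimethyloxiran-2-yl]methanol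
Conditions: Ti(Oi-Pr)4 (5 mol %), L-(+)-diethyl tartrate (6 mol %), t-BuOOH, 4 Å molecular sieves, CH2Cl2, −20 °C
Reagents that add atoms: tert-butyl hydroperoxide, CC(C)(C)OO
Why: Sharpless asymmetric epoxidation with the L-(+)-tartrate titanium catalyst delivers oxygen to one face of the E-allylic alcohol and sets both stereocentres of the C8 acyl group as (2S,3S).

Step 21
Reactants: 28 [(2S,3S)-2,3-dimethyloxiran-2-yl]methanol
Product: 29 (2R,3S)-2,3-dimethyloxirane-2-carboxylic acid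
Conditions: RuCl3·xH2O (2 mol %), NaIO4, CCl4/MeCN/H2O, rt
Reagents that add atoms: water, O
Why: Ruthenium tetroxide oxidation (formed catalytically from RuCl3 and NaIO4) converts the primary alcohol to the acid without touching the oxirane, the descriptor at C2 changing only because of the new priority order.

Step 22
Reactants: 26 (4Z)-1β,10α-epoxy-8β-hydroxy-3β-[(R)-2-methylbutanoyloxy]germacra-4,11(13)-dien-12,6α-olide; 29 (2R,3S)-2,3-dimethyloxirane-2-carboxylic acid
Product: 31 (4Z)-8β-{[(2R,3S)-2,3-dimethyloxirane-2-carbonyl]oxy}-1β,10α-epoxy-3β-[(R)-2-methylbutanoyloxy]germacra-4,11(13)-dien-12,6α-olide (1R,3S,6R,7R,8R,10R; CNP0265335.3), via mixed anhydride 30 (not isolated)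
Conditions: 29, 2,4,6-trichlorobenzoyl chloride, Et3N, THF, rt; then 26, DMAP, toluene, rt
Reagents that add atoms: none
Why: Yamaguchi esterification through the mixed anhydride acylates the hindered 8β-hydroxyl with retention at C8 and without opening either epoxide.

**Compound list**

1 | (R)-2-{[(4-methoxybenzyl)oxy]methyl}oxirane | COc1ccc(COC[C@H]2CO2)cc1 | starting material
2 | (R)-1-(PMBO)pent-4-yn-2-ol | C#CC[C@@H](O)COCc1ccc(OC)cc1 | intermediate
3 | (R)-tert-butyldimethyl{[1-(PMBO)pent-4-yn-2-yl]oxy}silane | C#CC[C@@H](O[Si](C)(C)C(C)(C)C)COCc1ccc(OC)cc1 | intermediate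
4 | dimethyl[(1E,4R)-2-methyl-5-(PMBO)-4-(TBSO)pent-1-en-1-yl]alumane | C[Al](C)/C=C(\C)C[C@@H](O[Si](C)(C)C(C)(C)C)COCc1ccc(OC)cc1 | intermediate
5 | (R,E)-tert-butyl{[5-iodo-4-methyl-1-(PMBO)pent-4-en-2-yl]oxy}dimethylsilane | I/C=C(\C)C[C@@H](O[Si](C)(C)C(C)(C)C)COCc1ccc(OC)cc1 | intermediate
6 | methyl (S)-oxirane-2-carboxylate | COC(=O)[C@@H]1CO1 | starting material
7 | chloro[(1E,4R)-2-methyl-5-(PMBO)-4-(TBSO)pent-1-en-1-yl]magnesium | Cl[Mg]/C=C(\C)C[C@@H](O[Si](C)(C)C(C)(C)C)COCc1ccc(OC)cc1 | intermediate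
8 | methyl (2S,4E,7R)-2-hydroxy-5-methyl-8-(PMBO)-7-(TBSO)oct-4-enoate | COC(=O)[C@@H](O)C/C=C(\C)C[C@@H](O[Si](C)(C)C(C)(C)C)COCc1ccc(OC)cc1 | intermediate
9 | (2S,4E,7R)-2-hydroxy-N-methoxy-N,5-dimethyl-8-(PMBO)-7-(TBSO)oct-4-enamide | CON(C)C(=O)[C@@H](O)C/C=C(\C)C[C@@H](O[Si](C)(C)C(C)(C)C)COCc1ccc(OC)cc1 | intermediate
10 | (3S,5E,8R)-3-hydroxy-6-methyl-9-(PMBO)-8-(TBSO)non-5-en-2-one | CC(=O)[C@@H](O)C/C=C(\C)C[C@@H](O[Si](C)(C)C(C)(C)C)COCc1ccc(OC)cc1 | intermediate
11 | (S)-4-methyl-5-[(2E,5R)-3-methyl-6-(PMBO)-5-(TBSO)hex-2-en-1-yl]furan-2(5H)-one | O=C1C=C(C)[C@@H](O1)C/C=C(\C)C[C@@H](O[Si](C)(C)C(C)(C)C)COCc1ccc(OC)cc1 | intermediate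
12 | (2Z,4S,6E,9R)-3,7-dimethyl-10-(PMBO)-9-(TBSO)deca-2,6-diene-1,4-diol | OC/C=C(/C)[C@@H](O)C/C=C(\C)C[C@@H](O[Si](C)(C)C(C)(C)C)COCc1ccc(OC)cc1 | intermediate
13 | (2Z,4S,6E,9R)-3,7-dimethyl-10-(PMBO)-1,9-bis(TBSO)deca-2,6-dien-4-ol | CC(C)(C)[Si](C)(C)OC/C=C(/C)[C@@H](O)C/C=C(\C)C[C@@H](O[Si](C)(C)C(C)(C)C)COCc1ccc(OC)cc1 | intermediate
14 | (R)-2-methylbutanoic acid | CC[C@@H](C)C(=O)O | starting material
15 | (2Z,4S,6E,9R)-3,7-dimethyl-10-(PMBO)-1,9-bis(TBSO)deca-2,6-dien-4-yl (R)-2-methylbutanoate | CC(C)(C)[Si](C)(C)OC/C=C(/C)[C@@H](OC(=O)[C@H](C)CC)C/C=C(\C)C[C@@H](O[Si](C)(C)C(C)(C)C)COCc1ccc(OC)cc1 | intermediate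
16 | (2Z,4S,6E,9R)-10-hydroxy-3,7-dimethyl-1,9-bis(TBSO)deca-2,6-dien-4-yl (R)-2-methylbutanoate | CC(C)(C)[Si](C)(C)OC/C=C(/C)[C@@H](OC(=O)[C@H](C)CC)C/C=C(\C)C[C@@H](O[Si](C)(C)C(C)(C)C)CO | intermediate
17 | (2Z,4S,6E,9R)-3,7-dimethyl-10-oxo-1,9-bis(TBSO)deca-2,6-dien-4-yl (R)-2-methylbutanoate | CC(C)(C)[Si](C)(C)OC/C=C(/C)[C@@H](OC(=O)[C@H](C)CC)C/C=C(\C)C[C@@H](O[Si](C)(C)C(C)(C)C)C=O | intermediate
18 | methyl acrylate | C=CC(=O)OC | starting material
19 | methyl (4R,6E,9S,10Z)-3-hydroxy-6,10-dimethyl-9-{[(R)-2-methylbutanoyl]oxy}-2-methylidene-4,12-bis(TBSO)dodeca-6,10-dienoate (C3 epimers) | CC(C)(C)[Si](C)(C)OC/C=C(/C)[C@@H](OC(=O)[C@H](C)CC)C/C=C(\C)C[C@@H](O[Si](C)(C)C(C)(C)C)C(O)C(=C)C(=O)OC | intermediate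
20 | methyl (2Z,4R,6E,9S,10Z)-2-(bromomethyl)-6,10-dimethyl-9-{[(R)-2-methylbutanoyl]oxy}-4,12-bis(TBSO)dodeca-2,6,10-trienoate | CC(C)(C)[Si](C)(C)OC/C=C(/C)[C@@H](OC(=O)[C@H](C)CC)C/C=C(\C)C[C@@H](O[Si](C)(C)C(C)(C)C)/C=C(\CBr)C(=O)OC | intermediate
21 | methyl (2Z,4R,6E,9S,10Z)-2-(bromomethyl)-12-hydroxy-6,10-dimethyl-9-{[(R)-2-methylbutanoyl]oxy}-4-(TBSO)dodeca-2,6,10-trienoate | OC/C=C(/C)[C@@H](OC(=O)[C@H](C)CC)C/C=C(\C)C[C@@H](O[Si](C)(C)C(C)(C)C)/C=C(\CBr)C(=O)OC | intermediate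
22 | methyl (2Z,4R,6E,9S,10Z)-2-(bromomethyl)-6,10-dimethyl-9-{[(R)-2-methylbutanoyl]oxy}-12-oxo-4-(TBSO)dodeca-2,6,10-trienoate | O=C/C=C(/C)[C@@H](OC(=O)[C@H](C)CC)C/C=C(\C)C[C@@H](O[Si](C)(C)C(C)(C)C)/C=C(\CBr)C(=O)OC | intermediate
23 | methyl (1(10)E,4Z)-3β-[(R)-2-methylbutanoyloxy]-8β-(TBSO)-6α-(trimethylsilyloxy)germacra-1(10),4,11(13)-trien-12-oate | COC(=O)C(=C)[C@H]1[C@H](O[Si](C)(C)C)/C=C(/C)[C@@H](OC(=O)[C@H](C)CC)C/C=C(\C)C[C@H]1O[Si](C)(C)C(C)(C)C | intermediate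
24 | (1(10)E,4Z)-3β-[(R)-2-methylbutanoyloxy]-8β-(TBSO)germacra-1(10),4,11(13)-trien-12,6α-olide | C=C1C(=O)O[C@@H]2/C=C(/C)[C@@H](OC(=O)[C@H](C)CC)C/C=C(\C)C[C@@H](O[Si](C)(C)C(C)(C)C)[C@@H]12 | intermediate
25 | (4Z)-1β,10α-epoxy-3β-[(R)-2-methylbutanoyloxy]-8β-(TBSO)germacra-4,11(13)-dien-12,6α-olide | C=C1C(=O)O[C@@H]2/C=C(/C)[C@@H](OC(=O)[C@H](C)CC)C[C@H]3O[C@]3(C)C[C@@H](O[Si](C)(C)C(C)(C)C)[C@@H]12 | intermediate
26 | (4Z)-1β,10α-epoxy-8β-hydroxy-3β-[(R)-2-methylbutanoyloxy]germacra-4,11(13)-dien-12,6α-olide | C=C1C(=O)O[C@@H]2/C=C(/C)[C@@H](OC(=O)[C@H](C)CC)C[C@H]3O[C@]3(C)C[C@@H](O)[C@@H]12 | intermediate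
27 | (E)-2-methylbut-2-en-1-ol | C/C=C(\C)CO | starting material
28 | [(2S,3S)-2,3-dimethyloxiran-2-yl]methanol | OC[C@]1(C)O[C@H]1C | intermediate
29 | (2R,3S)-2,3-dimethyloxirane-2-carboxylic acid | OC(=O)[C@]1(C)O[C@H]1C | intermediate
30 | (2R,3S)-2,3-dimethyloxirane-2-carboxylic 2,4,6-trichlorobenzoic anhydride | O=C(OC(=O)c1c(Cl)cc(Cl)cc1Cl)[C@]1(C)O[C@H]1C | intermediate
31 | (4Z)-8β-{[(2R,3S)-2,3-dimethyloxirane-2-carbonyl]oxy}-1β,10α-epoxy-3β-[(R)-2-methylbutanoyloxy]germacra-4,11(13)-dien-12,6α-olide | C=C1C(=O)O[C@@H]2/C=C(/C)[C@@H](OC(=O)[C@H](C)CC)C[C@H]3O[C@]3(C)C[C@@H](OC(=O)[C@]3(C)O[C@H]3C)[C@@H]12 | target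

**Totals and risks**

Total step count: 22. Longest linear sequence: 20 (steps 1–19 and 22; steps 20–21 make the side-chain acid).

Most likely to fail, step 17 (the proposed new step). The ring closure may lose to oligomerisation, to β-elimination of the C8 silyloxy group from the branched allylchromium isomer, or to Z/E drift of the enal. The ligand may also be mismatched with the C8 stereocentre; the (S,S) ligand is a choice by analogy, and its antipode is the first thing to try. The fallback uses known chemistry and closes the ring at C4=C5 instead of C6–C7; it sets out from 10 and comes back at 25. Ketone 10 is methylenated (Ph3P=CH2, THF) to the isopropenyl carbinol F1, which is esterified with 14 (DCC, DMAP) to the 2-methylbutanoate F2. A Shi epoxidation (fructose-derived ketone of the series that gives the 1R,10R product, KHSO5, K2CO3 buffer) of the only electron-rich alkene gives the epoxide F3 under reagent control. DDQ then gives the primary alcohol F4, Dess–Martin oxidation the aldehyde F5, the Morita–Baylis–Hillman reaction with 18 the adduct F6, and NBS/Me2S the allylic bromide F7. An intermolecular Barbier addition of F7 to acrolein (CrCl2, THF) with lactonisation gives the vinyl lactone F8, whose trans isomer is separated. Ring-closing metathesis with the second-generation Hoveyda–Grubbs catalyst at high dilution joins C4 and C5 to give 25.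

Second, step 18. The facial selectivity rests on the ring conformation of 24 and has no directing group, so the peracid may take the wrong face and give the 1α,10β-epoxide. The fallback sets out from 24 and comes back at 25. NBS in THF/H2O at 0 °C gives the bromohydrin F9 (bromonium ion on the outer face, water opening at the tertiary C10 from the other side). K2CO3 in acetone then closes the oxirane with inversion at C1, which puts the oxygen on the face opposite to the one a peracid takes.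

Third, step 13. The α-silyloxy aldehyde 17 is hindered, the amine-catalysed reaction takes days, and C8 can epimerise meanwhile. The fallback sets out from 17 and comes back at 19. Methyl propiolate is hydroaluminated (i-Bu2AlH, HMPA, THF, 0 °C) to the α-(methoxycarbonyl)vinylalane F10, a non-basic nucleophile that adds to 17 at −78 °C and gives 19 after aqueous work-up.

**Further compounds**

F1 | step 17 | isopropenyl carbinol, (3S,5E,8R)-2,6-dimethyl-9-(PMBO)-8-(TBSO)nona-1,5-dien-3-ol | C=C(C)[C@@H](O)C/C=C(\C)C[C@@H](O[Si](C)(C)C(C)(C)C)COCc1ccc(OC)cc1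
F2 | step 17 | 2-methylbutanoate, (3S,5E,8R)-2,6-dimethyl-9-(PMBO)-8-(TBSO)nona-1,5-dien-3-yl (R)-2-methylbutanoate | C=C(C)[C@@H](OC(=O)[C@H](C)CC)C/C=C(\C)C[C@@H](O[Si](C)(C)C(C)(C)C)COCc1ccc(OC)cc1
F3 | step 17 | epoxide, (3S,5R,6R,8R)-5,6-epoxy-2,6-dimethyl-9-(PMBO)-8-(TBSO)non-1-en-3-yl (R)-2-methylbutanoate | C=C(C)[C@@H](OC(=O)[C@H](C)CC)C[C@H]1O[C@]1(C)C[C@@H](O[Si](C)(C)C(C)(C)C)COCc1ccc(OC)cc1
F4 | step 17 | primary alcohol, (3S,5R,6R,8R)-5,6-epoxy-9-hydroxy-2,6-dimethyl-8-(TBSO)non-1-en-3-yl (R)-2-methylbutanoate | C=C(C)[C@@H](OC(=O)[C@H](C)CC)C[C@H]1O[C@]1(C)C[C@@H](O[Si](C)(C)C(C)(C)C)CO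
F5 | step 17 | aldehyde, (3S,5R,6R,8R)-5,6-epoxy-2,6-dimethyl-9-oxo-8-(TBSO)non-1-en-3-yl (R)-2-methylbutanoate | C=C(C)[C@@H](OC(=O)[C@H](C)CC)C[C@H]1O[C@]1(C)C[C@@H](O[Si](C)(C)C(C)(C)C)C=O
F6 | step 17 | Morita–Baylis–Hillman adduct of F5 and methyl acrylate (carbinol epimers) | C=C(C)[C@@H](OC(=O)[C@H](C)CC)C[C@H]1O[C@]1(C)C[C@@H](O[Si](C)(C)C(C)(C)C)C(O)C(=C)C(=O)OC
F7 | step 17 | allylic bromide, (Z)-2-(bromomethyl)enoate from F6 | C=C(C)[C@@H](OC(=O)[C@H](C)CC)C[C@H]1O[C@]1(C)C[C@@H](O[Si](C)(C)C(C)(C)C)/C=C(\CBr)C(=O)OC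
F8 | step 17 | vinyl lactone, 4,5-seco diene of 25 (vinyl on C6, isopropenyl on C3, configurations as in 25) | C=C1C(=O)O[C@H](C=C)[C@H]1[C@H](O[Si](C)(C)C(C)(C)C)C[C@@]2(C)O[C@@H]2C[C@H](OC(=O)[C@H](C)CC)C(C)=C
F9 | step 18 | bromohydrin, 1-bromo-10-hydroxy adduct of 24 (Br at C1 anti to the C10 hydroxyl) | C=C1C(=O)O[C@@H]2/C=C(/C)[C@@H](OC(=O)[C@H](C)CC)C[C@H](Br)[C@@](O)(C)C[C@@H](O[Si](C)(C)C(C)(C)C)[C@@H]12
F10 | step 13 | α-(methoxycarbonyl)vinylalane, methyl 2-(diisobutylalumanyl)acrylate | C=C(C(=O)OC)[Al](CC(C)C)CC(C)C
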